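**Retrosynthetic overview**
- Diplotrin A is an isomer of a 2-(methoxy-p-benzoquinonyl)-3-methoxyflavanone. The last disconnection is therefore the ring B C2'–O bond: para-oxygenation of a 3'-hydroxy-4'-methoxyflavanone, with the quinone then taking up the two hydrogens of C2–C3.
- The flavanone is opened at the O1–C2 bond (oxa-Michael ring closure of an α-methoxychalcone), which traces back to an ω-methoxy ketone and isovanillin.
- The ω-methoxy ketone, which already carries the future 3-OMe group, comes from 1,2,3-trimethoxybenzene and methoxyacetyl chloride.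
- Rings A and B are bought. Ring C is closed by C–O bond formation in step 2 and brought to the pyranone oxidation level in step 3. No protecting groups are used.

Assumption: the target SMILES has no stereocentre and no stable stereoaxis, so diplotrin A is a single achiral compound; racemic intermediates are acceptable and no enantiocontrol is needed.

**Step 1**
Reactants: 1 1,2,3-trimethoxybenzene; 2 methoxyacetyl chloride
Product: 4 1-(2-hydroxy-3,4-dimethoxyphenyl)-2-methoxyethan-1-one, via trimethoxyphenyl ketone 3 (not isolated)
Conditions: AlCl3 (2.5 equiv), CH2Cl2, 0 °C to reflux; 1 M HCl work-up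
Reagents that add atoms: none
Why: Friedel–Crafts acylation at C4 of 1 (para to one methoxy group, ortho to another) is followed in the same flask by chelation-directed AlCl3 cleavage of only the methyl ether ortho to the new carbonyl, the classical one-pot entry to 2-hydroxy-3,4-dimethoxyaryl ketones; no stereocentre is formed.

**Step 2**
Reactants: 4 1-(2-hydroxy-3,4-dimethoxyphenyl)-2-methoxyethan-1-one; 5 isovanillin (3-hydroxy-4-methoxybenzaldehyde)
Product: 7 rac-trans-2-(3-hydroxy-4-methoxyphenyl)-3,7,8-trimethoxychroman-4-one, via α-methoxychalcone 6 (not isolated)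
Conditions: pyrrolidine (1.5 equiv), EtOH, reflux; AcOH quench
Reagents that add atoms: none
Why: An amine-mediated Claisen–Schmidt (aldol) condensation gives chalcone 6, whose twisted α-substituted enone is closed by the ortho phenol in a 6-endo oxa-Michael addition that forms the O1–C2 bond of ring C and ties up the ring A phenol so that only the ring B phenol can be oxidised in step 3; C2 and C3 form racemic under thermodynamic control (trans major, some cis carried along) and both are erased in step 3.

**Step 3**
Reactants: 7 rac-trans-2-(3-hydroxy-4-methoxyphenyl)-3,7,8-trimethoxychroman-4-one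
Product: 9 diplotrin A, via flavanone quinone 8 (not isolated)
Conditions: ON(SO3K)2 (2.1 equiv), KH2PO4, H2O/acetone, 0 °C to rt; extract (EtOAc), switch to degassed MeCN; i-Pr2NEt/AcOH (1:1, 20 mol%), 40 °C, Ar
Reagents that add atoms: potassium nitrosodisulfonate ON(SO3K)2, [K+].[K+].[O]N(S(=O)(=O)[O-])S(=O)(=O)[O-]
Why: Proposed new method: a para-oxygenation/internal-redox relay in which the nitroxyl radical ON(SO3K)2 first forms the ring B C–O bond para to the free phenol (Teuber oxidation, known) to give p-quinone 8, after which the amine/acid buffer moves the C2–H proton onto the quinone (vinylogous enolisation to an o-quinone methide stabilised by the O1 lone pair) and then the C3–H proton likewise, so that the quinone accepts the two hydrogens of C2–C3 and becomes the hydroquinone while ring C becomes the 4-pyranone, a redox-neutral, irreversibly aromatising isomerisation (estimated more than 10 kcal/mol downhill) that needs no external dehydrogenating agent or reductant and removes both stereocentres; the closest known reaction types are the base-catalysed alkylquinone to o-quinone methide tautomerisation (prenylquinone to chromenol) and the isomerisation of (1-hydroxyalkyl)quinones to acylhydroquinones, neither of which has been used to desaturate a flavanone.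

**Compound list**
1 | 1,2,3-trimethoxybenzene | COc1cccc(OC)c1OC | starting material
2 | methoxyacetyl chloride | COCC(Cl)=O | starting material
3 | 2-methoxy-1-(2,3,4-trimethoxyphenyl)ethan-1-one (formed in the flask in step 1 as its AlCl3 complex, not isolated) | COCC(=O)c1ccc(OC)c(OC)c1OC | intermediate
4 | 1-(2-hydroxy-3,4-dimethoxyphenyl)-2-methoxyethan-1-one | COCC(=O)c1ccc(OC)c(OC)c1O | intermediate
5 | isovanillin (3-hydroxy-4-methoxybenzaldehyde) | COc1ccc(C=O)cc1O | starting material
6 | (Z)-3-(3-hydroxy-4-methoxyphenyl)-1-(2-hydroxy-3,4-dimethoxyphenyl)-2-methoxyprop-2-en-1-one (α-methoxychalcone, ring B aryl trans to the carbonyl, not isolated) | COc1ccc(C(=O)/C(OC)=C/c2ccc(OC)c(O)c2)c(O)c1OC | intermediate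
7 | rac-trans-2-(3-hydroxy-4-methoxyphenyl)-3,7,8-trimethoxychroman-4-one (racemate, drawn as the 2R,3R enantiomer; minor cis isomer carried along) | COc1ccc2c(c1OC)O[C@H](c1ccc(OC)c(O)c1)[C@@H](OC)C2=O | intermediate
8 | rac-trans-2-methoxy-5-(3,7,8-trimethoxy-4-oxochroman-2-yl)cyclohexa-2,5-diene-1,4-dione (racemate, drawn as the 2R,3R enantiomer, not isolated) | COc1ccc2c(c1OC)O[C@H](C1=CC(=O)C(OC)=CC1=O)[C@@H](OC)C2=O | intermediate
9 | diplotrin A, 2-(2,5-dihydroxy-4-methoxyphenyl)-3,7,8-trimethoxy-4H-chromen-4-one (achiral) | COc1cc(O)c(-c2oc3c(OC)c(OC)ccc3c(=O)c2OC)cc1O | target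

**Step count**
Total steps: 3. Longest linear sequence: 3 (1 to 4 to 7 to 9).

**Steps most likely to fail**

Step 3 (the proposed new relay) is the least certain. Its risks are:
- E1cB opening of ring C in 8 to a quinone chalcone, which could re-close 5-exo to a benzofuranone;
- amine-induced decomposition of the methoxyquinone;
- over-oxidation of 9 if any nitroxyl is carried over.

Hydrogen exchange between 9 and unreacted 8 is not a loss, because it is reversible and only the isomerisation is irreversible. The fallback uses known chemistry only; it sets out from 7 and comes back at 9. Catalytic I2 in DMSO at 120 °C dehydrogenates the flavanone to 2-(3-hydroxy-4-methoxyphenyl)-3,7,8-trimethoxy-4H-chromen-4-one F1. Teuber oxidation of F1 with ON(SO3K)2 in KH2PO4-buffered aqueous acetone gives 2-methoxy-5-(3,7,8-trimethoxy-4-oxo-4H-chromen-2-yl)cyclohexa-2,5-diene-1,4-dione F2. Reduction of F2 with Na2S2O4 in EtOAc/H2O gives 9.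

Step 1 can fail if the methoxyacetyl cation loses CO (giving methoxymethylation of 1) or if AlCl3 also cleaves the α-methoxy or 3-methoxy group. The fallback replaces the cationic acylation by an anionic one; it sets out from 1 and comes back at 4. Ortho-lithiation of 1 with n-BuLi/TMEDA in THF at 0 °C gives (2,3,4-trimethoxyphenyl)lithium F3. Acylation of F3 with the Weinreb amide N,2-dimethoxy-N-methylacetamide (CON(C)C(=O)COC) gives ketone 3, now isolated. BCl3 in CH2Cl2 at −78 to 0 °C then cleaves only the methyl ether ortho to the carbonyl to give 4.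

Step 2 can stall at the aldol or chalcone stage, because the α-methoxy ketone is hindered and the free phenol of 5 is partly deprotonated, and it may leave a chalcone/flavanone mixture. The fallback is a stepwise, protected sequence; it sets out from 4 and comes back at 7. KOH-mediated Claisen–Schmidt condensation of 4 with commercial 3-(benzyloxy)-4-methoxybenzaldehyde (COc1ccc(C=O)cc1OCc1ccccc1) in EtOH gives (Z)-3-[3-(benzyloxy)-4-methoxyphenyl]-1-(2-hydroxy-3,4-dimethoxyphenyl)-2-methoxyprop-2-en-1-one F4. NaOAc in refluxing EtOH cyclises F4 to rac-trans-2-[3-(benzyloxy)-4-methoxyphenyl]-3,7,8-trimethoxychroman-4-one F5. Hydrogenolysis of F5 (H2, Pd/C, palladium metal on carbon, EtOAc, rt) gives 7.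

**Further compounds**
F1 | step 3 | 2-(3-hydroxy-4-methoxyphenyl)-3,7,8-trimethoxy-4H-chromen-4-one | COc1ccc(-c2oc3c(OC)c(OC)ccc3c(=O)c2OC)cc1O
F2 | step 3 | 2-methoxy-5-(3,7,8-trimethoxy-4-oxo-4H-chromen-2-yl)cyclohexa-2,5-diene-1,4-dione | COC1=CC(=O)C(c2oc3c(OC)c(OC)ccc3c(=O)c2OC)=CC1=O
F3 | step 1 | (2,3,4-trimethoxyphenyl)lithium | [Li]c1ccc(OC)c(OC)c1OC
F4 | step 2 | (Z)-3-[3-(benzyloxy)-4-methoxyphenyl]-1-(2-hydroxy-3,4-dimethoxyphenyl)-2-methoxyprop-2-en-1-one | COc1ccc(C(=O)/C(OC)=C/c2ccc(OC)c(OCc3ccccc3)c2)c(O)c1OC
F5 | step 2 | rac-trans-2-[3-(benzyloxy)-4-methoxyphenyl]-3,7,8-trimethoxychroman-4-one (drawn as the 2R,3R enantiomer) | COc1ccc2c(c1OC)O[C@H](c1ccc(OC)c(OCc3ccccc3)c1)[C@@H](OC)C2=O
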